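**Retrosynthetic overview**
- Target ⇐ hydrogenolysis of its catechol dibenzyl ether ⇐ addition of a 3,4‑dimethoxybenzyl Grignard reagent to a cis‑5‑aryl‑4‑(silyloxymethyl)dihydrofuran‑3(2H)‑one, anti to both ring substituents (sets the C(OH)(benzyl) centre).
- That furanone ⇐ enantioconvergent 7→5 ring contraction of the triethylsilyl enol ether of a racemic 2‑aryl‑1,3‑dioxepan‑5‑one (acetal C–O traded for the ring C–C bond; sets the other two stereocentres).
- Dioxepanone ⇐ hydroboration/oxidation of the 4,7‑dihydro‑1,3‑dioxepine acetal of (Z)‑but‑2‑ene‑1,4‑diol and 3,4‑bis(benzyloxy)benzaldehyde.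
- Both aryl units ⇐ catechol (O‑benzylation/formylation; O‑methylation/chloromethylation).
- Ring order: seven‑membered acetal first, then contraction to the only ring of the target.

Assumption: the IDPi enantiomer that gives (4R,5R)‑10 is found by a short screen (both are made from (R)‑ or (S)‑BINOL); (S,S) is written below.

**Route**

Step 1
Reactants: 1 catechol (benzene‑1,2‑diol)
Product: 2 1,2‑bis(benzyloxy)benzene
Conditions: BnBr (2.2 equiv), K2CO3, DMF, 60 °C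
Reagents that add atoms: benzyl bromide, BrCc1ccccc1
Why: Williamson ether synthesis masks both phenols as hydrogenolysable benzyl ethers; no stereocentre.

Step 2
Reactants: 2 1,2‑bis(benzyloxy)benzene
Product: 3 3,4‑bis(benzyloxy)benzaldehyde
Conditions: Cl2CHOMe, SnCl4, CH2Cl2, −78 → −20 °C; H2O
Reagents that add atoms: dichloromethyl methyl ether, COC(Cl)Cl; water, O
Why: Rieche formylation places CHO para to one benzyloxy group, and cold SnCl4 should spare the benzyl ethers.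

Step 3
Reactants: 3 3,4‑bis(benzyloxy)benzaldehyde; 4 (Z)‑but‑2‑ene‑1,4‑diol
Product: 5 2‑[3,4‑bis(benzyloxy)phenyl]‑4,7‑dihydro‑1,3‑dioxepine
Conditions: PPTS (cat.), toluene, reflux, Dean–Stark
Reagents that add atoms: none
Why: acid‑catalysed acetalisation, with the cis‑alkene pre‑organising the diol for seven‑membered ring closure; product is achiral.

Step 4
Reactants: 5 2‑[3,4‑bis(benzyloxy)phenyl]‑4,7‑dihydro‑1,3‑dioxepine
Product: 8 (±)‑2‑[3,4‑bis(benzyloxy)phenyl]‑1,3‑dioxepan‑5‑one, via alkylborane 6 (not isolated), via borate ester 7 (not isolated)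
Conditions: BH3·SMe2, THF, 0 °C → rt; then NMO (5 equiv), TPAP (5 mol%), 4 Å MS, CH2Cl2, rt
Reagents that add atoms: N‑methylmorpholine N‑oxide, C[N+]1([O-])CCOCC1; borane–dimethyl sulfide, C[S+](C)[BH3-] (boron of 6 and 7 only)
Why: hydroboration of the symmetrical alkene gives one borane, and amine‑oxide C–B oxidation followed by Ley–Griffith oxidation gives the ketone in one pot; the acetal stereocentre of racemic 8 is erased in step 6.

Step 5
Reactants: 8 (±)‑2‑[3,4‑bis(benzyloxy)phenyl]‑1,3‑dioxepan‑5‑one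
Product: 9 (±)‑{[2‑(3,4‑bis(benzyloxy)phenyl)‑4,7‑dihydro‑1,3‑dioxepin‑5‑yl]oxy}triethylsilane
Conditions: LDA, TESCl (in situ quench), THF–DMPU, −78 °C; Et3N, pentane work‑up
Reagents that add atoms: chlorotriethylsilane, CC[Si](Cl)(CC)CC
Why: kinetic lithium amide deprotonation of an α‑alkoxy ketone is expected at the non‑oxygenated α′‑CH2 (C6), and the in situ silyl quench traps the β‑alkoxy enolate before elimination (regioselective silyl enol ether formation).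

Step 6
Reactants: 9 (±)‑{[2‑(3,4‑bis(benzyloxy)phenyl)‑4,7‑dihydro‑1,3‑dioxepin‑5‑yl]oxy}triethylsilane
Product: 10 (4R,5R)‑5‑[3,4‑bis(benzyloxy)phenyl]‑4‑{[(triethylsilyl)oxy]methyl}dihydrofuran‑3(2H)‑one
Conditions: (S,S)‑IDPi (BINOL‑derived imidodiphosphorimidate, silylated in situ, 2 mol%), toluene, −78 °C; Et3N quench
Reagents that add atoms: none
Why: Proposed new method: the silylium–IDPi ion pair ionises the C2–O1 acetal bond of racemic 9, giving an achiral aryl oxocarbenium ion on O3 (the only ion that can close to a five‑membered ring), the tethered enol silane attacks it 5‑(enolendo) inside the chiral anion pocket, and silyl transfer from the ketone oxygen to the released C7 alkoxide turns the catalyst over, so the seven‑membered acetal contracts enantioconvergently to the furanone with C4 and C5 set together; cis is expected because the E‑oxocarbenium and the ring‑fixed enol silane (CH2OSi "inside") can only meet in a twisted envelope that puts aryl and CH2OSi on one face (kinetic control at −78 °C); closest known reactions are the Lewis‑acid [1,3] O→C ring contraction of 4,5‑dihydro‑1,3‑dioxepines to tetrahydrofuran‑3‑carbaldehydes, the Petasis–Ferrier rearrangement and IDPi‑catalysed Mukaiyama additions to acetal‑derived oxocarbenium ions.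

Step 7
Reactants: 1 catechol (benzene‑1,2‑diol)
Product: 11 1,2‑dimethoxybenzene (veratrole)
Conditions: MeI (2.5 equiv), K2CO3, acetone, reflux
Reagents that add atoms: iodomethane, CI
Why: Williamson O‑methylation installs the two methyl ethers of the target.

Step 8
Reactants: 11 1,2‑dimethoxybenzene
Product: 12 4‑(chloromethyl)‑1,2‑dimethoxybenzene
Conditions: (CH2O)n, HCl (g), CH2Cl2, 0–5 °C; used crude
Reagents that add atoms: formaldehyde (as paraformaldehyde), C=O; hydrogen chloride, Cl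
Why: Blanc chloromethylation occurs para to a methoxy group of the activated arene.

Step 9
Reactants: 10 (4R,5R)‑5‑[3,4‑bis(benzyloxy)phenyl]‑4‑{[(triethylsilyl)oxy]methyl}dihydrofuran‑3(2H)‑one; 12 4‑(chloromethyl)‑1,2‑dimethoxybenzene
Product: 15 (3R,4R,5R)‑5‑[3,4‑bis(benzyloxy)phenyl]‑3‑(3,4‑dimethoxybenzyl)‑4‑(hydroxymethyl)tetrahydrofuran‑3‑ol, via benzylic Grignard reagent 13 (not isolated), via triethylsilyl ether 14 (not isolated)
Conditions: 12, Mg (activated), THF, 0 °C; add to 10 + LaCl3·2LiCl, THF, −78 °C; then 1 M HCl, THF, 0 °C → rt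
Reagents that add atoms: magnesium, [Mg] (in 13 only)
Why: lanthanide‑promoted Grignard 1,2‑addition outruns enolisation, the benzyl group enters anti to the cis CH2OSi and aryl groups so the new tertiary OH is cis to both (3R), and the acidic work‑up removes the silyl group.

Step 10
Reactants: 15 (3R,4R,5R)‑5‑[3,4‑bis(benzyloxy)phenyl]‑3‑(3,4‑dimethoxybenzyl)‑4‑(hydroxymethyl)tetrahydrofuran‑3‑ol
Product: 16 (3R,4R,5R)‑5‑(3,4‑dihydroxyphenyl)‑3‑(3,4‑dimethoxybenzyl)‑4‑(hydroxymethyl)tetrahydrofuran‑3‑ol (CNP0115253.1)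
Conditions: H2 (1 atm), 10% Pd/C, EtOAc–MeOH, rt, stopped after 2 equiv H2
Reagents that add atoms: none
Why: hydrogenolysis of the two aryl benzyl ethers is much faster than cleavage of the ring benzylic C–O bond; no stereocentre is touched.

**Compound list**
1 | catechol (benzene‑1,2‑diol) | Oc1ccccc1O | starting material
2 | 1,2‑bis(benzyloxy)benzene | c1ccc(COc2ccccc2OCc2ccccc2)cc1 | intermediate
3 | 3,4‑bis(benzyloxy)benzaldehyde | O=Cc1ccc(OCc2ccccc2)c(OCc2ccccc2)c1 | intermediate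
4 | (Z)‑but‑2‑ene‑1,4‑diol | OC/C=C\CO | starting material
5 | 2‑[3,4‑bis(benzyloxy)phenyl]‑4,7‑dihydro‑1,3‑dioxepine | C1=CCOC(c2ccc(OCc3ccccc3)c(OCc3ccccc3)c2)OC1 | intermediate
6 | {2‑[3,4‑bis(benzyloxy)phenyl]‑1,3‑dioxepan‑5‑yl}borane (racemic, diastereomer mixture) | BC1CCOC(c2ccc(OCc3ccccc3)c(OCc3ccccc3)c2)OC1 | intermediate
7 | 2‑[3,4‑bis(benzyloxy)phenyl]‑1,3‑dioxepan‑5‑yl dihydrogen borate (racemic, diastereomer mixture) | OB(O)OC1CCOC(c2ccc(OCc3ccccc3)c(OCc3ccccc3)c2)OC1 | intermediate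
8 | (±)‑2‑[3,4‑bis(benzyloxy)phenyl]‑1,3‑dioxepan‑5‑one | O=C1CCOC(c2ccc(OCc3ccccc3)c(OCc3ccccc3)c2)OC1 | intermediate
9 | (±)‑{[2‑(3,4‑bis(benzyloxy)phenyl)‑4,7‑dihydro‑1,3‑dioxepin‑5‑yl]oxy}triethylsilane | CC[Si](CC)(CC)OC1=CCOC(c2ccc(OCc3ccccc3)c(OCc3ccccc3)c2)OC1 | intermediate
10 | (4R,5R)‑5‑[3,4‑bis(benzyloxy)phenyl]‑4‑{[(triethylsilyl)oxy]methyl}dihydrofuran‑3(2H)‑one | O=C1CO[C@@H](c2ccc(OCc3ccccc3)c(OCc3ccccc3)c2)[C@H]1CO[Si](CC)(CC)CC | intermediate
11 | 1,2‑dimethoxybenzene (veratrole) | COc1ccccc1OC | intermediate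
12 | 4‑(chloromethyl)‑1,2‑dimethoxybenzene | COc1ccc(CCl)cc1OC | intermediate
13 | (3,4‑dimethoxybenzyl)magnesium chloride | COc1ccc(C[Mg]Cl)cc1OC | intermediate
14 | (3R,4R,5R)‑5‑[3,4‑bis(benzyloxy)phenyl]‑3‑(3,4‑dimethoxybenzyl)‑4‑{[(triethylsilyl)oxy]methyl}tetrahydrofuran‑3‑ol | COc1ccc(C[C@]2(O)CO[C@@H](c3ccc(OCc4ccccc4)c(OCc4ccccc4)c3)[C@H]2CO[Si](CC)(CC)CC)cc1OC | intermediate
15 | (3R,4R,5R)‑5‑[3,4‑bis(benzyloxy)phenyl]‑3‑(3,4‑dimethoxybenzyl)‑4‑(hydroxymethyl)tetrahydrofuran‑3‑ol | COc1ccc(C[C@]2(O)CO[C@@H](c3ccc(OCc4ccccc4)c(OCc4ccccc4)c3)[C@H]2CO)cc1OC | intermediate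
16 | (3R,4R,5R)‑5‑(3,4‑dihydroxyphenyl)‑3‑(3,4‑dimethoxybenzyl)‑4‑(hydroxymethyl)tetrahydrofuran‑3‑ol | COc1ccc(C[C@]2(O)CO[C@@H](c3ccc(O)c(O)c3)[C@H]2CO)cc1OC | target

**Count and risks**
Total steps: 10. Longest linear sequence: 8 (steps 1–6, 9, 10 from catechol).

Step 6 (new ring contraction) may give low ee, the trans isomer or no turnover. The known‑chemistry fallback sets out from 5 and returns at 10. m‑CPBA/NaHCO3 gives the meso epoxide 4‑[3,4‑bis(benzyloxy)phenyl]‑3,5,8‑trioxabicyclo[5.1.0]octane F2. Desymmetrising β‑elimination with a chiral lithium amide gives the vinyl acetal (5S)‑2‑[3,4‑bis(benzyloxy)phenyl]‑4,5‑dihydro‑1,3‑dioxepin‑5‑ol F3 (its acetal centre is irrelevant). TESCl/imidazole gives {[(5S)‑2‑(3,4‑bis(benzyloxy)phenyl)‑4,5‑dihydro‑1,3‑dioxepin‑5‑yl]oxy}triethylsilane F4. The established TMSOTf‑promoted [1,3] O→C ring contraction of 4,5‑dihydro‑1,3‑dioxepines (−78 °C, kinetic 2,3‑cis, new bond anti to the silyloxy group) gives (2R,3R,4S)‑2‑[3,4‑bis(benzyloxy)phenyl]‑4‑[(triethylsilyl)oxy]tetrahydrofuran‑3‑carbaldehyde F5. NaBH4 gives [(2R,3R,4S)‑2‑[3,4‑bis(benzyloxy)phenyl]‑4‑[(triethylsilyl)oxy]tetrahydrofuran‑3‑yl]methanol F6. AcOH–H2O–THF gives (3S,4S,5R)‑5‑[3,4‑bis(benzyloxy)phenyl]‑4‑(hydroxymethyl)tetrahydrofuran‑3‑ol F7. TESCl (1.0 equiv, −78 °C) silylates only the primary hydroxyl to give (3S,4S,5R)‑5‑[3,4‑bis(benzyloxy)phenyl]‑4‑{[(triethylsilyl)oxy]methyl}tetrahydrofuran‑3‑ol F8, and Dess–Martin oxidation of F8 gives 10.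

Step 5 (regioselective enol silane) may deprotonate at the α‑alkoxy C4 or lose the β‑alkoxide. The fallback sets out from 8 and returns at 9. Dehydrogenation (IBX, DMSO, 65 °C, or Pd(TFA)2/DMSO/O2) can only form a C6=C7 double bond and gives the enone 2‑[3,4‑bis(benzyloxy)phenyl]‑1,3‑dioxepin‑5(4H)‑one F1. Rh‑catalysed 1,4‑hydrosilylation (Et3SiH, [RhCl(PPh3)3]) then gives 9 with the enol double bond fixed.

Step 9 (benzyl addition) may suffer Wurtz coupling of 12, enolisation with C4 epimerisation, or β‑elimination of silanolate. The fallback sets out from 10 (arene from 11) and returns at 14. Dimethylsulfonium methylide (Me3S+ I−, KHMDS, THF, −20 °C, Corey–Chaykovsky) adds from the open face to give (3S,6R,7R)‑6‑[3,4‑bis(benzyloxy)phenyl]‑7‑{[(triethylsilyl)oxy]methyl}‑1,5‑dioxaspiro[2.4]heptane F9. Veratrole 11 is brominated (NBS, MeCN) to 4‑bromo‑1,2‑dimethoxybenzene F10 and converted with Mg into (3,4‑dimethoxyphenyl)magnesium bromide F11. CuI‑catalysed opening of F9 at its CH2 by F11 gives 14, which is desilylated as in step 9 to 15.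

Further compounds
F1 | step 5 | 2‑[3,4‑bis(benzyloxy)phenyl]‑1,3‑dioxepin‑5(4H)‑one (racemic) | O=C1COC(c2ccc(OCc3ccccc3)c(OCc3ccccc3)c2)OC=C1
F2 | step 6 | 4‑[3,4‑bis(benzyloxy)phenyl]‑3,5,8‑trioxabicyclo[5.1.0]octane (meso, both C4 epimers) | C1OC(c2ccc(OCc3ccccc3)c(OCc3ccccc3)c2)OCC2OC12
F3 | step 6 | (5S)‑2‑[3,4‑bis(benzyloxy)phenyl]‑4,5‑dihydro‑1,3‑dioxepin‑5‑ol | O[C@@H]1COC(c2ccc(OCc3ccccc3)c(OCc3ccccc3)c2)OC=C1
F4 | step 6 | {[(5S)‑2‑(3,4‑bis(benzyloxy)phenyl)‑4,5‑dihydro‑1,3‑dioxepin‑5‑yl]oxy}triethylsilane | CC[Si](CC)(CC)O[C@@H]1COC(c2ccc(OCc3ccccc3)c(OCc3ccccc3)c2)OC=C1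
F5 | step 6 | (2R,3R,4S)‑2‑[3,4‑bis(benzyloxy)phenyl]‑4‑[(triethylsilyl)oxy]tetrahydrofuran‑3‑carbaldehyde | CC[Si](CC)(CC)O[C@@H]1CO[C@@H](c2ccc(OCc3ccccc3)c(OCc3ccccc3)c2)[C@H]1C=O
F6 | step 6 | [(2R,3R,4S)‑2‑[3,4‑bis(benzyloxy)phenyl]‑4‑[(triethylsilyl)oxy]tetrahydrofuran‑3‑yl]methanol | CC[Si](CC)(CC)O[C@@H]1CO[C@@H](c2ccc(OCc3ccccc3)c(OCc3ccccc3)c2)[C@H]1CO
F7 | step 6 | (3S,4S,5R)‑5‑[3,4‑bis(benzyloxy)phenyl]‑4‑(hydroxymethyl)tetrahydrofuran‑3‑ol | O[C@@H]1CO[C@@H](c2ccc(OCc3ccccc3)c(OCc3ccccc3)c2)[C@H]1CO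
F8 | step 6 | (3S,4S,5R)‑5‑[3,4‑bis(benzyloxy)phenyl]‑4‑{[(triethylsilyl)oxy]methyl}tetrahydrofuran‑3‑ol | O[C@@H]1CO[C@@H](c2ccc(OCc3ccccc3)c(OCc3ccccc3)c2)[C@H]1CO[Si](CC)(CC)CC
F9 | step 9 | (3S,6R,7R)‑6‑[3,4‑bis(benzyloxy)phenyl]‑7‑{[(triethylsilyl)oxy]methyl}‑1,5‑dioxaspiro[2.4]heptane | C1O[C@]12CO[C@@H](c3ccc(OCc4ccccc4)c(OCc4ccccc4)c3)[C@H]2CO[Si](CC)(CC)CC
F10 | step 9 | 4‑bromo‑1,2‑dimethoxybenzene | COc1ccc(Br)cc1OC
F11 | step 9 | (3,4‑dimethoxyphenyl)magnesium bromide | COc1ccc([Mg]Br)cc1OC
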